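The millimolar was the unit I reached for first: Friday's and Wednesday's runs had the same equivalents of Z and the same mol% of L, yet their mean G stood at 53.5% and 73.3%. Sunday's, at 1 mM of D and 0.0075 mol% of L, stood at 69.7%.

all flasks: Z 1.05 equiv (in portions, 3)

| charge | D | L | remark | time |
|---|---|---|---|---|
| Friday's | 0.50 mM | 0.015 mol% | run made earlier; portions every 6.0 s |  |
| Wednesday's | 0.75 mM | 0.015 mol% | run made earlier; portions every 6.0 s |  |
| Sunday's | 1 mM | 0.0075 mol% | run made earlier; portions every 6.0 s |  |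
| flask | 1.0 mM | 0.015 mol% | the portions of Z follow each other after 6.0 s, the first at the start | 4.0 h |

| run | time / h | D / % | G / % |
|---|---|---|---|
| Friday's | 0.333 | 45.9 | 52.6 |
| Friday's | 1.00 | 47.6 | 54.3 |
| Friday's | 1.50 | 45.4 | 52.8 |
| Friday's | 2.50 | 45.5 | 52.5 |
| Friday's | 4.00 | 44.2 | 54.3 |
| Friday's | 5.00 | 48.3 | 54.4 |
| Wednesday's | 0.833 | 26.3 | 72.7 |
| Wednesday's | 1.50 | 26.0 | 74.0 |
| Wednesday's | 2.50 | 27.1 | 73.6 |
| Wednesday's | 3.00 | 28.0 | 71.8 |
| Wednesday's | 4.00 | 28.3 | 73.9 |
| Wednesday's | 5.00 | 25.8 | 74.0 |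
| Sunday's | 1.00 | 29.5 | 70.0 |
| Sunday's | 2.00 | 28.1 | 70.1 |
| Sunday's | 3.00 | 30.5 | 69.3 |
| Sunday's | 4.00 | 28.9 | 70.1 |
| Sunday's | 5.00 | 28.3 | 68.8 |

(each reading ± 1 percentage point)

- a reading or a percentage of G counts all its forms, free or not

1. conversion of D at 4.0 h
2. amount of G at 4.0 h, in percent of the D charged

Friday's G read 52.6% at 0.333 h and 54.4% at 5.00 h, with D, the limiting reagent, still at 48.3%, so I took L to die early. If the rate is first order in D, Z and L, and L has a fixed lifetime, a flask has a reach: ln[(e − x)/(e(1 − x))]/(e − 1), with x the conversion and e the equivalents of Z. The reach then goes with cL times cD at the start. The three runs gave reaches of 1.07, 2.46 and 2.08.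

I went to the flask by two ways. Sunday's run had the flask's cD and half its loading, so proportion to L gave a reach of 4.15 and 82.9%. Separately, Friday's and Wednesday's runs gave a log–log slope in cD of 2.06; carried on from Wednesday's, it gave 4.46 and 84.0%. They parted by 1.1 percentage points, with a single reading scattering by 1 point, so I convicted neither and took the middle in logarithms, the flask's reach 4.30, which gives 83.4%.

The forecast stood at 83.4% conversion and 83.4% G, on a ratio it called “nicely constant”.

The flask gave 83.6% conversion and 83.6% G at 4.0 h.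

    J ⇌ G, rate k1*(cs1 - [G]) while solid is left; crystals form when [G] > cs1 (solubility = 0.540 mM, k = 0.410 s⁻¹)
    D + L ⇌ E (K = 540 M⁻¹, k = 7.40 × 10⁶ M⁻¹ s⁻¹)
    L → X (k = 0.0100 s⁻¹)
    Q → L + G (k = 150 s⁻¹)
    Z + E ⇌ Q (K = 16000 M⁻¹, k = 7.30 × 10⁵ M⁻¹ s⁻¹)

At 4.00 h the catalyst stood 100% as X, L going to X with a half-life of 1.2 min by that step alone. Scaled by loading, my reach becomes 10.6 for the neighbour flask charged with 0.037 mol% of L, which gives 93.6%, and that neighbour flask gave 93.7%.

The readings are simulated with made-up constants; noise was put on by code.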